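Count the starting material.

| flask | starting material | partner | remark | time |
|---|---|---|---|---|
| blue | 22 mM | 1.1 equiv | the very flask that is asked about, followed so far |  |
| green | 22 mM | 0.55 equiv | run made earlier |  |
| flask | 22 mM | 1.10 equiv |  | 80 min |

| run | time / min | product / % | starting material / % |
|---|---|---|---|
| blue | 10.0 | 28.1 | 7.6 |
| blue | 20.0 | 31.0 | 3.3 |
| blue | 30.0 | 33.6 | 3.0 |
| blue | 40.0 | 34.8 | 2.1 |
| blue | 50.0 | 35.9 | 1.7 |
| blue | 60.0 | 36.2 | 2.1 |
| green | 2.50 | 4.2 | 33.9 |
| green | 5.00 | 7.7 | 19.4 |
| green | 8.00 | 9.1 | 12.1 |
| green | 10.0 | 10.1 | 9.6 |
| green | 12.0 | 11.8 | 8.1 |
| green | 15.0 | 12.0 | 6.0 |

(scatter of a reading: 0.5 percentage points)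

- east: change nothing and wait 25 min more
- north: at 80 min add starting material, 50.0 % of the amount charged, then wait 25 min
- south-west: at 80 min add partner, 100 % of the amount charged, then wait 25 min
- north-east: at 80 min take out 90 % of the product then present, then wait 25 min

- what is taken out of product is counted as made
- additions bring no volume worth counting

1. product, in percent of the starting material first charged, at 80 min
2. the remedy with the largest gain of product, or "none" below 2 percentage points (east / north / south-west / north-east / none)
3. product present, with what was taken out counted in, in percent of the starting material first charged, after east
4. product present, with what was taken out counted in, in percent of the starting material first charged, after north-east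

**The balance.** I wrote one balance for the blue run: whatever was neither free starting material nor product formed an unseen share, which stood at 61.7 % at the last reading. Free starting material had stopped falling by then, since its last three readings, 2.1 %, 1.7 % and 2.1 %, lay within the scatter of 0.5 percentage points. A low level beside so large a stock suggested exchange between the two, with the stock as a resting state. So I averaged the last two blue readings and divided free starting material by the unseen share, which gave 0.0306; I call this the hold ratio.

**Second way.** The last reading of the green run gave the same ratio as 0.0732, which is larger than the blue value, so one of them cheated. Starting material in the green run was still dropping, from 8.1 % to 6.0 % between its last two readings, so I kept the blue value.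

**My reckoning.** Blue product climbed steadily at the end, and that pace added 1.7 points by 80 min, giving 37.9 %. The hold ratio then put free starting material at 1.90 %. East promised 2.2 points more. Neither run had product taken out, so I had no reading for north-east, and I set it level with east as a guess.

A full charge of partner at least doubles what is free, and doubling partner from green to blue multiplied product at 10.0 min by 2.78. South-west therefore offered about 6 points, reckoned for a mere doubling of partner. Scaling the green product to the added starting material offered north about 6 points. The two estimates stood level, but a full charge was reckoned there at its least effect on free partner, so I chose south-west.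

**The forecast.** The forecast gave 37 %, 37.9 % after east and 38 % after north-east, and it chose north, where I differed, on the ground that “Fresh SM meets remaining partner”.

**The flask.** The flask gave 38.3 %, then 39.9 % after east and 39.9 % after north-east, and south-west gained most, 8.4 points against 5.4 points for north.

    starting material + partner ⇌ intermediate A (K = 69.0 M⁻¹, k = 0.350 M⁻¹ s⁻¹)
    starting material ⇌ intermediate B (K = 4.20, k = 0.00600 s⁻¹)
    partner + intermediate A → product (k = 0.240 M⁻¹ s⁻¹)
    intermediate B ⇌ intermediate C (K = 2.10, k = 0.00320 s⁻¹)
    intermediate C ⇌ intermediate D (K = 0.730, k = 0.00340 s⁻¹)
    intermediate C ⇌ intermediate E (K = 0.980, k = 0.00140 s⁻¹)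
    starting material ⇌ intermediate E (k = 1.30 × 10⁻⁴ s⁻¹)

**Hold ratio.** Intermediates A to E together held 59.9 % at 80.0 min. The hold ratio, applied to this flask's unseen share, gives 1.83 % free starting material, and the flask held 1.85 %. Applied to the neighbour flask charged with 8.8 mM of starting material, it gives 2.38 %, and that flask held 2.48 %.

Readings and results were computed with made-up constants; the scatter is artificial.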